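Start from early times: the violet and red runs share their charges of partner and free catalyst and differ in starting material.

| flask | starting material | partner | free catalyst | remark |
|---|---|---|---|---|
| violet | 0.010 M | 0.015 M | 38 µM | the very flask that is asked about, followed so far |
| red | 0.0050 M | 0.015 M | 38 µM | run made earlier |
| flask | 0.010 M | 0.0150 M | 38 µM |  |

- violet (time / min: product / %, starting material / %): 1.50: 3.4, 97.3; 2.50: 5.1, 95.0; 4.00: 7.9, 91.7; 5.00: 10.6, 89.3; 8.00: 14.8, 84.2; 12.0: 22.6, 76.8; 20.0: 35.4, 64.0
- red (time / min: product / %, starting material / %): 15.0: 48.7, 50.5; 30.0: 83.3, 16.6; 40.0: 95.0, 4.9; 60.0: 100.7, 1.2; 80.0: 100.1, 1.0; 90.0: 100.3, 0

(standard deviation of a reading: 0.5 percentage points)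

- percent here means starting material units held: one spent catalyst counts as two
- steps under discussion: starting material + catalyst intermediate B -> catalyst intermediate C; partner + free catalyst -> catalyst intermediate A; catalyst intermediate C -> free catalyst + product; 2 catalyst intermediate C -> spent catalyst; catalyst intermediate A -> by-product + catalyst intermediate B; 2 free catalyst <-> resting dimer
- no earlier run changes the charge of free catalyst; that part of a forecast is a guess
- no earlier run changes the charge of partner; that part of a forecast is a guess

- apparent order in partner when 20% of the starting material are converted (percent change of the rate of making product for one percent more partner charged)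
- apparent order in free catalyst when 20% of the starting material are converted (percent change of the rate of making product for one percent more free catalyst charged)
- factor on the rate of making product when 20% of the starting material are converted if free catalyst is charged twice over

1. The violet run, charged with twice the starting material of the red run, makes 0.177 mM min⁻¹ of product on average up to 20.0 min. The red run makes 0.162 mM min⁻¹ up to 15.0 min.

2. Picture the round as steps in series, each holding a share of the time per turn. If the partner step and the starting-material step were equal, each would hold half, and that symmetric case is your zero. The reading gives the starting-material share, the percent change of rate per percent more starting material, 0.125, which is less than that.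

3. Bound from above: at 20% conversion, with one partner used per product, c(partner) is 13.0 mM. One percent more charged is therefore 1.15 percent more present. Giving the partner step everything the share leaves yields 1.01.

4. Bound from below: if steps free of partner took as much as the partner step, you get 0.505. That is a symmetric guess, not a proof, because no run changes the partner. I commit to the upper end, 1.01, for ord_B.

5. The forecast gives 0.8, 0.75 and 1.7. Its partner order lies inside the bracket, lower than my commitment: “Charged partner leverages this slightly, but A→B may share control”. Its catalyst numbers are a declared guess.

    starting material + catalyst intermediate B → catalyst intermediate C (k = 68.0 M⁻¹ s⁻¹)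
    partner + free catalyst → catalyst intermediate A (k = 14.0 M⁻¹ s⁻¹)
    catalyst intermediate C → free catalyst + product (k = 3.30 s⁻¹)
    2 catalyst intermediate C → spent catalyst (k = 8.10 M⁻¹ s⁻¹)
    catalyst intermediate A → by-product + catalyst intermediate B (k = 7.70 s⁻¹)
    2 free catalyst ⇌ resting dimer, settled at all times (K = 28000 M⁻¹)

The violet flask gives 1.0 in partner, 0.72 in free catalyst and a factor of 1.61. At 0.400 h it holds 42.5% of its catalyst as free catalyst, the resting state, more than the 38.4% as resting dimer, with 16.3% as catalyst intermediate B. Now carry the share 0.125 along the run, with the partner part growing as 1/c(partner) and the rest as 1/c(starting material). At conversion 0.7 the rate over that at 20% comes to 0.570, and the flask gives 0.58.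

Readings and results are simulated with constants of no real substance; scatter was added.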